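**Plan**

- Numbering used: oxolane O1–C2–C3–C4–C5, with C3 carrying the benzylic carbon C6 and C4 the carbinol carbon C7; the target is (3R,4S,7S). The enabling feature is that O1 lies between two bare CH2 groups (C2, C5) and the C3/C4 substituents are cis, the pattern left when CH2=O(+)–CH2(−) adds to a cyclic Z-alkene.
- Retrosynthesis: remove the silyl groups, take C7–OH back to a ketone, cut the C7–aryl bond (Weinreb amide plus aryllithium), and trace C6–H back to a benzylic lactone C6–O bond. Then cut C2–C3 and C4–C5 together ([3+2]) to a γ-aryl butenolide and the parent carbonyl ylide, and cut the butenolide C=C by metathesis back to the acrylate of a resolved aryl vinyl carbinol.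
- Forward order: the lactone ring is made by ring-closing metathesis, the oxolane ring by cycloaddition onto it, and the lactone ring is then opened by hydrogenolysis (which also frees the phenol). The second aryl ring is joined at C7 as a ketone, which is reduced, and the phenols are desilylated.
- Stereochemistry: a lipase resolution sets (S)-C6. This centre steers the dipole anti to its aryl group, fixing C3 (R) and C4 (S) cis, and is then erased. C7 (S) comes from a Corey–Bakshi–Shibata reduction.

Key step: step 6

Remark on the chemistry: 3-(benzyloxy)-4-methoxybenzaldehyde is taken as purchasable (otherwise one benzylation of isovanillin), and the lipase is assumed to show its usual preference for acylating the (R)-1-arylalkanol.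

**Route**

Step 1
Reactants: 1 3-(benzyloxy)-4-methoxybenzaldehyde
Product: 2 rac-1-[3-(benzyloxy)-4-methoxyphenyl]prop-2-en-1-ol
Conditions: CH2=CHMgBr, THF, 0 °C; aq. NH4Cl
Reagents that add atoms: vinylmagnesium bromide, C=C[Mg]Br
Why: Grignard 1,2-addition of the vinyl nucleophile to the aryl aldehyde should give the allylic benzylic carbinol as a racemate, the new stereocentre being sorted out in the next step.

Step 2
Reactants: 2 rac-1-[3-(benzyloxy)-4-methoxyphenyl]prop-2-en-1-ol
Product: 3 (S)-1-[3-(benzyloxy)-4-methoxyphenyl]prop-2-en-1-ol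
Conditions: immobilised Candida antarctica lipase B, vinyl acetate, MTBE, 30 °C, stopped just beyond half conversion; chromatography
Reagents that add atoms: none
Why: Lipase-catalysed kinetic resolution by irreversible transesterification should acylate the (R)-carbinol (aryl in the large pocket, vinyl in the medium one) and leave the (S)-alcohol, whose enantiopurity rises as conversion passes one half.

Step 3
Reactants: 3 (S)-1-[3-(benzyloxy)-4-methoxyphenyl]prop-2-en-1-ol; 4 acryloyl chloride
Product: 5 (S)-1-[3-(benzyloxy)-4-methoxyphenyl]prop-2-en-1-yl prop-2-enoate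
Conditions: Et3N, CH2Cl2, −20 to 0 °C
Reagents that add atoms: none
Why: O-acylation of the alcohol by the acid chloride (esterification) leaves the C–O bond of the stereocentre intact, so the (S) configuration is carried over, and the low temperature limits ionisation of the electron-rich allylic benzylic ester.

Step 4
Reactants: 5 (S)-1-[3-(benzyloxy)-4-methoxyphenyl]prop-2-en-1-yl prop-2-enoate
Product: 6 (S)-5-[3-(benzyloxy)-4-methoxyphenyl]furan-2(5H)-one
Conditions: second-generation Grubbs catalyst (H2IMes)(PCy3)Cl2Ru=CHPh (5 mol %), CH2Cl2 (0.01 M), 40 °C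
Reagents that add atoms: none
Why: Ring-closing olefin metathesis between the allylic vinyl group and the acrylate expels ethylene and should close the five-membered unsaturated lactone without involving the stereocentre.

Step 5
Reactants: 7 (trimethylsilyl)methanol
Product: 8 chloromethyl (trimethylsilyl)methyl ether
Conditions: (CH2O)n, HCl (g), neat, 0 °C; dried over CaCl2, distilled
Reagents that add atoms: paraformaldehyde (as formaldehyde), C=O; hydrogen chloride, Cl
Why: Chloromethylation of an alcohol (hemiformal formation, then replacement of the hemiacetal hydroxyl by chloride) is the standard entry to α-chloro ethers and should give the bifunctional ylide precursor.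

Step 6
Reactants: 6 (S)-5-[3-(benzyloxy)-4-methoxyphenyl]furan-2(5H)-one; 8 chloromethyl (trimethylsilyl)methyl ether
Product: 10 (3S,3aR,6aS)-3-[3-(benzyloxy)-4-methoxyphenyl]tetrahydro-1H,3H-furo[3,4-c]furan-1-one, via carbonyl ylide 9 (not isolated)
Conditions: CsF (flame-dried), MeCN, rt, slow addition of 8
Reagents that add atoms: none
Why: Fluoride attacks silicon of 8 and the α-oxy carbanion so released expels chloride (1,3-elimination) to give the parent carbonyl ylide 9, which adds across the C=C bond of 6 in a concerted, suprafacial 1,3-dipolar cycloaddition. The closest known reaction type is the [3+2] cycloaddition of this same fluoride-generated, non-stabilised carbonyl ylide with acrylates, maleates, fumarates and enones, of which an α,β-unsaturated γ-lactone is a cyclic member. The oxolane ring closes by intermolecular [3+2] annulation in which C2–C3 and C4–C5 are formed together, the new ring ending up cis-fused to the lactone. The two new stereocentres (C3 and C4 of the target) must be cis because both bonds are made on one face of a Z-olefin held in a five-membered ring, and their absolute sense is dictated by the (S)-configured C6, whose aryl group covers one face so that the dipole enters anti to it. The step needs π-facial selectivity and survival of the C6 configuration up to the moment of cycloaddition: the first is secured by the flat butenolide carrying a single large γ-substituent, the second by keeping the medium weakly basic (sparingly soluble CsF in MeCN, slow addition of 8, excess of the dipole precursor). Regioselectivity does not arise, since the dipole is symmetrical.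

Step 7
Reactants: 10 (3S,3aR,6aS)-3-[3-(benzyloxy)-4-methoxyphenyl]tetrahydro-1H,3H-furo[3,4-c]furan-1-one
Product: 11 (3S,4R)-4-(3-hydroxy-4-methoxybenzyl)tetrahydrofuran-3-carboxylic acid
Conditions: H2 (3 atm), 10% Pd/C, EtOAc–AcOH, rt
Reagents that add atoms: none
Why: Catalytic hydrogenolysis should cleave both benzylic C–O bonds (the benzyl ether and the lactone C–O bond at the electron-rich benzylic carbon), turning the directing stereocentre into the C6 methylene and freeing the C7 carboxyl, while C3 and C4 stay cis because no bond to them is touched.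

Step 8
Reactants: 11 (3S,4R)-4-(3-hydroxy-4-methoxybenzyl)tetrahydrofuran-3-carboxylic acid
Product: 12 (3S,4R)-4-(3-hydroxy-4-methoxybenzyl)-N-methoxy-N-methyltetrahydrofuran-3-carboxamide
Conditions: MeNHOMe·HCl, EDC·HCl, HOBt, N-methylmorpholine, CH2Cl2, 0 °C to rt
Reagents that add atoms: N,O-dimethylhydroxylamine hydrochloride, CNOC.Cl
Why: Carbodiimide/HOBt amide coupling should give the Weinreb amide selectively at the carboxyl, since the active ester is aminolysed faster than it acylates the phenol, and the mild conditions should leave the α-stereocentre cis.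

Step 9
Reactants: 12 (3S,4R)-4-(3-hydroxy-4-methoxybenzyl)-N-methoxy-N-methyltetrahydrofuran-3-carboxamide
Product: 13 (3S,4R)-4-[3-(tert-butyldimethylsilyloxy)-4-methoxybenzyl]-N-methoxy-N-methyltetrahydrofuran-3-carboxamide
Conditions: TBSCl, imidazole, DMF, rt
Reagents that add atoms: tert-butyldimethylsilyl chloride, CC(C)(C)[Si](C)(C)Cl
Why: Silylation of the phenol installs a fluoride-labile group that tolerates aryllithium and borane and can be removed at the end without hydrogenolytic risk to the benzylic alcohol.

Step 10
Reactants: 14 5-bromo-2-methoxyphenol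
Product: 15 tert-butyl(5-bromo-2-methoxyphenoxy)dimethylsilane
Conditions: TBSCl, imidazole, DMF, rt
Reagents that add atoms: tert-butyldimethylsilyl chloride, CC(C)(C)[Si](C)(C)Cl
Why: The same phenol silylation gives the aryl bromide in a form fit for bromine–lithium exchange.

Step 11
Reactants: 13 (3S,4R)-4-[3-(tert-butyldimethylsilyloxy)-4-methoxybenzyl]-N-methoxy-N-methyltetrahydrofuran-3-carboxamide; 15 tert-butyl(5-bromo-2-methoxyphenoxy)dimethylsilane
Product: 18 [3-(tert-butyldimethylsilyloxy)-4-methoxyphenyl]{(3S,4R)-4-[3-(tert-butyldimethylsilyloxy)-4-methoxybenzyl]tetrahydrofuran-3-yl}methanone, via aryllithium 16 (not isolated), via lithium hemiaminal adduct 17 (not isolated)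
Conditions: 15, n-BuLi, THF, −78 °C; then 13, −78 °C; aq. NH4Cl at −78 °C
Reagents that add atoms: none
Why: Bromine–lithium exchange gives the aryllithium, which adds once to the N-methoxy-N-methylamide (Weinreb ketone synthesis) because the chelated tetrahedral adduct persists until the cold quench, and the low temperature and modest basicity of an aryllithium should leave the α-centre C4 cis.

Step 12
Reactants: 18 [3-(tert-butyldimethylsilyloxy)-4-methoxyphenyl]{(3S,4R)-4-[3-(tert-butyldimethylsilyloxy)-4-methoxybenzyl]tetrahydrofuran-3-yl}methanone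
Product: 19 (S)-[3-(tert-butyldimethylsilyloxy)-4-methoxyphenyl]{(3S,4R)-4-[3-(tert-butyldimethylsilyloxy)-4-methoxybenzyl]tetrahydrofuran-3-yl}methanol
Conditions: 1-methyl-3,3-diphenyltetrahydro-1H,3H-pyrrolo[1,2-c][1,3,2]oxazaborole [Me-CBS] (0.5 equiv; enantiomer chosen for the (7S) product), BH3·SMe2, THF, −20 °C; MeOH
Reagents that add atoms: none
Why: In the Corey–Bakshi–Shibata reduction the ketone binds to the ring boron with its aryl group as the large substituent and takes hydride from the nitrogen-bound borane through a six-membered transition state, which with the chosen catalyst enantiomer should deliver the (S)-carbinol at C7 under reagent control.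

Step 13
Reactants: 19 (S)-[3-(tert-butyldimethylsilyloxy)-4-methoxyphenyl]{(3S,4R)-4-[3-(tert-butyldimethylsilyloxy)-4-methoxybenzyl]tetrahydrofuran-3-yl}methanol
Product: 20 5-{(S)-hydroxy[(3S,4R)-4-(3-hydroxy-4-methoxybenzyl)tetrahydrofuran-3-yl]methyl}-2-methoxyphenol
Conditions: Bu4NF, AcOH, THF, 0 °C
Reagents that add atoms: none
Why: Fluoride-mediated desilylation should cleave both aryl silyl ethers through pentacoordinate silicon, with acetic acid buffering the phenoxides, and leave the benzylic alcohol and all three stereocentres untouched.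

**Compound list**

1 | 3-(benzyloxy)-4-methoxybenzaldehyde | COc1ccc(C=O)cc1OCc1ccccc1 | starting material
2 | rac-1-[3-(benzyloxy)-4-methoxyphenyl]prop-2-en-1-ol | COc1ccc(C(O)C=C)cc1OCc1ccccc1 | intermediate
3 | (S)-1-[3-(benzyloxy)-4-methoxyphenyl]prop-2-en-1-ol | COc1ccc([C@@H](O)C=C)cc1OCc1ccccc1 | intermediate
4 | acryloyl chloride | C=CC(=O)Cl | starting material
5 | (S)-1-[3-(benzyloxy)-4-methoxyphenyl]prop-2-en-1-yl prop-2-enoate | COc1ccc([C@@H](OC(=O)C=C)C=C)cc1OCc1ccccc1 | intermediate
6 | (S)-5-[3-(benzyloxy)-4-methoxyphenyl]furan-2(5H)-one | COc1ccc([C@H]2OC(=O)C=C2)cc1OCc1ccccc1 | intermediate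
7 | (trimethylsilyl)methanol | C[Si](C)(C)CO | starting material
8 | chloromethyl (trimethylsilyl)methyl ether | C[Si](C)(C)COCCl | intermediate
9 | parent carbonyl ylide, formaldehyde O-methylide (not isolated) | C=[O+][CH2-] | intermediate
10 | (3S,3aR,6aS)-3-[3-(benzyloxy)-4-methoxyphenyl]tetrahydro-1H,3H-furo[3,4-c]furan-1-one | COc1ccc([C@H]2OC(=O)[C@@H]3COC[C@H]23)cc1OCc1ccccc1 | intermediate
11 | (3S,4R)-4-(3-hydroxy-4-methoxybenzyl)tetrahydrofuran-3-carboxylic acid | COc1ccc(C[C@H]2COC[C@H]2C(=O)O)cc1O | intermediate
12 | (3S,4R)-4-(3-hydroxy-4-methoxybenzyl)-N-methoxy-N-methyltetrahydrofuran-3-carboxamide | COc1ccc(C[C@H]2COC[C@H]2C(=O)N(C)OC)cc1O | intermediate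
13 | (3S,4R)-4-[3-(tert-butyldimethylsilyloxy)-4-methoxybenzyl]-N-methoxy-N-methyltetrahydrofuran-3-carboxamide | COc1ccc(C[C@H]2COC[C@H]2C(=O)N(C)OC)cc1O[Si](C)(C)C(C)(C)C | intermediate
14 | 5-bromo-2-methoxyphenol | COc1ccc(Br)cc1O | starting material
15 | tert-butyl(5-bromo-2-methoxyphenoxy)dimethylsilane | COc1ccc(Br)cc1O[Si](C)(C)C(C)(C)C | intermediate
16 | [3-(tert-butyldimethylsilyloxy)-4-methoxyphenyl]lithium (not isolated) | COc1ccc([Li])cc1O[Si](C)(C)C(C)(C)C | intermediate
17 | lithium alkoxide of the tetrahedral N-methoxy-N-methyl hemiaminal adduct, configuration at the new carbon not defined (not isolated) | COc1ccc(C[C@H]2COC[C@H]2C(O[Li])(N(C)OC)c2ccc(OC)c(O[Si](C)(C)C(C)(C)C)c2)cc1O[Si](C)(C)C(C)(C)C | intermediate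
18 | [3-(tert-butyldimethylsilyloxy)-4-methoxyphenyl]{(3S,4R)-4-[3-(tert-butyldimethylsilyloxy)-4-methoxybenzyl]tetrahydrofuran-3-yl}methanone | COc1ccc(C[C@H]2COC[C@H]2C(=O)c2ccc(OC)c(O[Si](C)(C)C(C)(C)C)c2)cc1O[Si](C)(C)C(C)(C)C | intermediate
19 | (S)-[3-(tert-butyldimethylsilyloxy)-4-methoxyphenyl]{(3S,4R)-4-[3-(tert-butyldimethylsilyloxy)-4-methoxybenzyl]tetrahydrofuran-3-yl}methanol | COc1ccc(C[C@H]2COC[C@H]2[C@H](O)c2ccc(OC)c(O[Si](C)(C)C(C)(C)C)c2)cc1O[Si](C)(C)C(C)(C)C | intermediate
20 | 5-{(S)-hydroxy[(3S,4R)-4-(3-hydroxy-4-methoxybenzyl)tetrahydrofuran-3-yl]methyl}-2-methoxyphenol | COc1ccc(C[C@H]2COC[C@H]2[C@H](O)c2ccc(OC)c(O)c2)cc1O | target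

**Count**

Total steps: 13. Longest linear sequence: 11 steps (steps 1–4, 6–9, 11–13, from compound 1); steps 5 and 10 are side branches.

**Steps most likely to fail**

1. Step 6. The doubly activated γ-position of the butenolide (benzylic and vinylogous to the lactone carbonyl) may be deprotonated and reprotonated by fluoride before the dipole is intercepted, which would erode the enantiopurity carried into the cycloadduct; self-condensation of the dipole may also hold conversion down. The fallback moves the source of absolute configuration behind the cycloaddition, where this exchange is harmless. It sets out from the racemic carbinol 2 and omits the resolution. Acylation with 4 (Et3N, CH2Cl2) should give racemic 1-[3-(benzyloxy)-4-methoxyphenyl]prop-2-en-1-yl prop-2-enoate F1, and metathesis with the same ruthenium catalyst the racemic butenolide F2. Cycloaddition with 8 and CsF then gives the racemic cis-fused cycloadduct F3, whose relative configuration is still fixed by anti addition. Hydrogenolysis (H2, Pd/C) gives the racemic cis acid F4. This acid is resolved by fractional crystallisation with an enantiopure amine chosen in a salt screen, for instance as the 1-phenylethylammonium salt of the (3S,4R) acid F5. Acidification (dilute HCl, EtOAc) then liberates 11, where the route resumes at step 8; the configuration of the resolved acid would be confirmed by comparison with 11 made through 6.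

2. Step 11. The aryllithium may act as a base and enolise the amide (or the ketone once released), which would equilibrate the C4 centre toward the trans-disubstituted oxolane; incomplete exchange or attack at silicon would lower conversion. The fallback replaces the organolithium addition by a base-free cross-coupling and sets out from 11. Thioesterification (EtSH, EDC·HCl, cat. DMAP, CH2Cl2) should give S-ethyl (3S,4R)-4-(3-hydroxy-4-methoxybenzyl)tetrahydrofuran-3-carbothioate F6, and silylation (TBSCl, imidazole) S-ethyl (3S,4R)-4-[3-(tert-butyldimethylsilyloxy)-4-methoxybenzyl]tetrahydrofuran-3-carbothioate F7. The aryllithium 16 is quenched with B(OiPr)3 and hydrolysed mildly to [3-(tert-butyldimethylsilyloxy)-4-methoxyphenyl]boronic acid F8. Liebeskind–Srogl coupling of F7 with F8 (Pd2(dba)3, tri(2-furyl)phosphine, Cu(O2CC4H3S) [CuTC], THF, 50 °C) forms the C7–aryl bond under neutral conditions and comes back to the route at ketone 18.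

3. Step 12. Facial selectivity may be poor or mismatched, because the α-branched, cis-substituted oxolane can compete with the aryl group as the large substituent and the resident stereocentres bias the carbonyl faces on their own. The fallback gives up catalyst control and sets out from 18. Reduction with NaBH4 (MeOH–THF, −20 °C) gives both C7 epimers; 19 is separated by chromatography from the (R)-carbinol epimer F9. F9 is re-oxidised to 18 with Dess–Martin periodinane (NaHCO3, CH2Cl2) and passed through the reduction again, so that material is funnelled to 19, where the route resumes at step 13.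

**Further compounds**

F1 | step 6 | rac-1-[3-(benzyloxy)-4-methoxyphenyl]prop-2-en-1-yl prop-2-enoate | COc1ccc(C(OC(=O)C=C)C=C)cc1OCc1ccccc1
F2 | step 6 | rac-5-[3-(benzyloxy)-4-methoxyphenyl]furan-2(5H)-one | COc1ccc(C2OC(=O)C=C2)cc1OCc1ccccc1
F3 | step 6 | rac-(3S*,3aR*,6aS*)-3-[3-(benzyloxy)-4-methoxyphenyl]tetrahydro-1H,3H-furo[3,4-c]furan-1-one (racemate; one enantiomer drawn) | COc1ccc([C@H]2OC(=O)[C@@H]3COC[C@H]23)cc1OCc1ccccc1
F4 | step 6 | rac-cis-4-(3-hydroxy-4-methoxybenzyl)tetrahydrofuran-3-carboxylic acid (racemate; one enantiomer drawn) | COc1ccc(C[C@H]2COC[C@H]2C(=O)O)cc1O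
F5 | step 6 | 1-phenylethylammonium (3S,4R)-4-(3-hydroxy-4-methoxybenzyl)tetrahydrofuran-3-carboxylate (the structure does not show the hand of the enantiopure amine) | COc1ccc(C[C@H]2COC[C@H]2C(=O)[O-])cc1O.CC([NH3+])c1ccccc1
F6 | step 11 | S-ethyl (3S,4R)-4-(3-hydroxy-4-methoxybenzyl)tetrahydrofuran-3-carbothioate | COc1ccc(C[C@H]2COC[C@H]2C(=O)SCC)cc1O
F7 | step 11 | S-ethyl (3S,4R)-4-[3-(tert-butyldimethylsilyloxy)-4-methoxybenzyl]tetrahydrofuran-3-carbothioate | COc1ccc(C[C@H]2COC[C@H]2C(=O)SCC)cc1O[Si](C)(C)C(C)(C)C
F8 | step 11 | [3-(tert-butyldimethylsilyloxy)-4-methoxyphenyl]boronic acid | COc1ccc(B(O)O)cc1O[Si](C)(C)C(C)(C)C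
F9 | step 12 | (R)-[3-(tert-butyldimethylsilyloxy)-4-methoxyphenyl]{(3S,4R)-4-[3-(tert-butyldimethylsilyloxy)-4-methoxybenzyl]tetrahydrofuran-3-yl}methanol | COc1ccc(C[C@H]2COC[C@H]2[C@@H](O)c2ccc(OC)c(O[Si](C)(C)C(C)(C)C)c2)cc1O[Si](C)(C)C(C)(C)C
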